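**Retrosynthetic overview**

1. The target is opened to a γ-hydroxy ketone carrying three tert-butyl esters and a C3/C4 acetonide. One acid step removes all protecting groups and closes both rings of the 2,8-dioxabicyclo[3.2.1]octane (five-membered ring through O8 first, then six-membered ring through O2), which fixes C1.
2. Key disconnection C5–C6: a ketone homoenolate (a β-zincio ketone carrying the whole C1 side chain, released from a cyclopropanol) adds to the C5 keto group of an α-keto ester and sets C5.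
3. The α-keto ester comes from the enolate of D-tartrate acetonide and tert-butyl chlorooxoacetate (C3 from the chiral pool, C4 by anti-acylation).
4. The cyclopropanol comes from a Kulinkovich reaction of a γ,δ-unsaturated ester, made by Johnson–Claisen rearrangement (E-olefin) of an isopropenyl carbinol, itself from an Evans benzylation (side-chain stereocentre).
5. Ring order: the temporary dioxolane and cyclopropane first; the two rings of the target last, in the same flask.

Assumption: the SMILES is read as the (1S,3S,4S,5R) core with a (3E,5S) side chain (6,7-dideoxysqualestatin H5); di-tert-butyl D-tartrate, tert-butyl chlorooxoacetate and Zn[N(SiMe3)2]2 are taken as purchasable.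

**Step 1**
Reactants: 1 (4R)-4-benzyl-3-propanoyl-1,3-oxazolidin-2-one; 2 benzyl bromide
Product: 4 (4R)-4-benzyl-3-[(2S)-2-methyl-3-phenylpropanoyl]-1,3-oxazolidin-2-one, via sodium Z-enolate 3 (not isolated)
Conditions: NaN(SiMe3)2 (1.1 equiv), THF, −78 °C, 45 min; then 2 (2 equiv), −78 → −20 °C
Reagents that add atoms: none
Why: Evans asymmetric alkylation; the chelated Z-enolate is benzylated on the face opposite the C4 benzyl group of the (R)-auxiliary, which gives the 2S centre (dr above 95:5, raised further by chromatography or crystallisation).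

**Step 2**
Reactants: 4 (4R)-4-benzyl-3-[(2S)-2-methyl-3-phenylpropanoyl]-1,3-oxazolidin-2-one
Product: 5 (2S)-2-methyl-3-phenylpropan-1-ol
Conditions: LiBH4 (1.5 equiv), THF, 0 → 23 °C; aqueous NaOH work-up
Reagents that add atoms: none
Why: Reductive cleavage of the N-acyloxazolidinone at the exocyclic carbonyl by borohydride, which does not touch the α-stereocentre and returns the auxiliary.

**Step 3**
Reactants: 5 (2S)-2-methyl-3-phenylpropan-1-ol
Product: 6 (2S)-2-methyl-3-phenylpropanal
Conditions: Dess–Martin periodinane (1.2 equiv), CH2Cl2, 0 → 23 °C, 1 h; used crude at once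
Reagents that add atoms: none
Why: Dess–Martin oxidation is near-neutral and non-enolising, so the α-stereocentre of the aldehyde is kept.

**Step 4**
Reactants: 6 (2S)-2-methyl-3-phenylpropanal; 7 isopropenylmagnesium bromide
Product: 8 (4S)-2,4-dimethyl-5-phenylpent-1-en-3-ol (mixture of C3 epimers)
Conditions: CH2=C(CH3)MgBr (1.5 equiv, 0.5 M in THF), THF, −78 → 0 °C; aqueous NH4Cl
Reagents that add atoms: none
Why: Grignard 1,2-addition to the aldehyde; the new carbinol centre forms as an epimer mixture that does not matter because it becomes sp2 in step 5.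

**Step 5**
Reactants: 8 (4S)-2,4-dimethyl-5-phenylpent-1-en-3-ol; 9 triethyl orthoacetate
Product: 12 ethyl (4E,6S)-4,6-dimethyl-7-phenylhept-4-enoate, via mixed orthoester 10 (not isolated), via ketene acetal 11 (not isolated)
Conditions: CH3C(OEt)3 (6 equiv), EtCO2H (0.1 equiv), 140 °C, 4 h, ethanol distilled off
Reagents that add atoms: none
Why: Johnson–Claisen [3,3] rearrangement through a chair transition state with the CH(CH3)CH2Ph group equatorial, so both carbinol epimers converge on the E-trisubstituted olefin while the C6 stereocentre is untouched.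

**Step 6**
Reactants: 12 ethyl (4E,6S)-4,6-dimethyl-7-phenylhept-4-enoate; 13 ethylmagnesium bromide
Product: 14 1-[(3E,5S)-3,5-dimethyl-6-phenylhex-3-en-1-yl]cyclopropan-1-ol
Conditions: EtMgBr (2.6 equiv, added over 2 h), Ti(OiPr)4 (0.2 equiv), THF, 0 → 23 °C; aqueous NH4Cl
Reagents that add atoms: none
Why: Kulinkovich cyclopropanation; the titanacyclopropane formed from EtMgBr and Ti(OiPr)4 acts as a 1,2-dicarbanion toward the ester, the trisubstituted alkene does not take part, and no stereocentre is formed.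

**Step 7**
Reactants: 15 di-tert-butyl D-tartrate
Product: 16 di-tert-butyl (4S,5S)-2,2-dimethyl-1,3-dioxolane-4,5-dicarboxylate
Conditions: 2-methoxypropene (3 equiv), PPTS (0.05 equiv), CH2Cl2, 0 → 23 °C
Reagents that add atoms: 2-methoxypropene, COC(C)=C
Why: Acid-catalysed ketalisation of the diol under conditions mild enough for tert-butyl esters; both stereocentres come unchanged from D-tartrate.

**Step 8**
Reactants: 16 di-tert-butyl (4S,5S)-2,2-dimethyl-1,3-dioxolane-4,5-dicarboxylate; 17 tert-butyl chlorooxoacetate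
Product: 19 di-tert-butyl (4S,5S)-4-[2-(tert-butoxy)-2-oxoacetyl]-2,2-dimethyl-1,3-dioxolane-4,5-dicarboxylate, via lithium enolate 18 (not isolated)
Conditions: LiN(iPr)2 (1.05 equiv), THF, −78 °C, 20 min; cannulated into 17 (2 equiv), THF, −78 °C, 1 h; aqueous NH4Cl at −78 °C
Reagents that add atoms: none
Why: Claisen-type C-acylation of the tartrate acetonide ester enolate; the acid chloride enters anti to the neighbouring tert-butyl ester, so the new quaternary centre (C4 of the target) is S, and the product has no α-hydrogen left at that carbon.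

**Step 9**
Reactants: 14 1-[(3E,5S)-3,5-dimethyl-6-phenylhex-3-en-1-yl]cyclopropan-1-ol; 19 di-tert-butyl (4S,5S)-4-[2-(tert-butoxy)-2-oxoacetyl]-2,2-dimethyl-1,3-dioxolane-4,5-dicarboxylate
Product: 22 di-tert-butyl (4S,5S)-4-[(2R,8E,10S)-1-(tert-butoxy)-2-hydroxy-8,10-dimethyl-1,5-dioxo-11-phenylundec-8-en-2-yl]-2,2-dimethyl-1,3-dioxolane-4,5-dicarboxylate, via zinc bis(cyclopropanolate) 20 (not isolated), via bis(homoenolate)zinc 21 (not isolated)
Conditions: 14 (1.5 equiv), Zn[N(SiMe3)2]2 (0.75 equiv), THF–DMSO (4:1), 23 °C, 1 h; then 19 (1.0 equiv), 0 → 23 °C; aqueous NH4Cl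
Reagents that add atoms: none
Why: Proposed new method: the zinc cyclopropanolate 20 opens under strain release to the β-zincio ketone 21 (a ketone homoenolate, nucleophilic at C6 although C6 is β to the C1 carbonyl), and this dialkylzinc-type reagent adds to the doubly activated, non-enolisable keto group of 19, which binds zinc through the C5 keto oxygen and the dioxolane oxygen on C4 so that the alkyl group arrives anti to the C4 tert-butyl ester and C5 becomes R; the closest known reaction types are the ring opening of zinc cyclopropanolates to zinc homoenolates used in conjugate additions and allylations, the homo-Reformatsky addition of zinc and titanium ester homoenolates to carbonyl compounds, and the uncatalysed addition of dialkylzincs to α-keto esters.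

**Step 10**
Reactants: 22 di-tert-butyl (4S,5S)-4-[(2R,8E,10S)-1-(tert-butoxy)-2-hydroxy-8,10-dimethyl-1,5-dioxo-11-phenylundec-8-en-2-yl]-2,2-dimethyl-1,3-dioxolane-4,5-dicarboxylate
Product: 24 (1S,3S,4S,5R)-1-[(3E,5S)-3,5-dimethyl-6-phenylhex-3-en-1-yl]-4-hydroxy-2,8-dioxabicyclo[3.2.1]octane-3,4,5-tricarboxylic acid, via triacid acetonide 23 (not isolated)
Conditions: TFA/CH2Cl2/H2O (20:10:1), 23 °C, 18 h; evaporation; reverse-phase HPLC
Reagents that add atoms: none
Why: Acidolysis of the three tert-butyl esters followed by thermodynamic transketalisation, in which the C1 oxocarbenium ion formed from the C5 hydroxyl and the ketone is captured by the C3 oxygen as acetone leaves, so the C1 configuration (S) is dictated by the C3 and C5 centres.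

**Compound list**

1 | (4R)-4-benzyl-3-propanoyl-1,3-oxazolidin-2-one | CCC(=O)N1[C@H](Cc2ccccc2)COC1=O | starting material
2 | benzyl bromide | BrCc1ccccc1 | starting material
3 | sodium (1Z)-1-[(4R)-4-benzyl-2-oxo-1,3-oxazolidin-3-yl]prop-1-en-1-olate (sodium Z-enolate of 1) | C/C=C(\[O-])N1[C@H](Cc2ccccc2)COC1=O.[Na+] | intermediate
4 | (4R)-4-benzyl-3-[(2S)-2-methyl-3-phenylpropanoyl]-1,3-oxazolidin-2-one | C[C@@H](Cc1ccccc1)C(=O)N1[C@H](Cc2ccccc2)COC1=O | intermediate
5 | (2S)-2-methyl-3-phenylpropan-1-ol | C[C@@H](Cc1ccccc1)CO | intermediate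
6 | (2S)-2-methyl-3-phenylpropanal | C[C@@H](Cc1ccccc1)C=O | intermediate
7 | isopropenylmagnesium bromide (prop-1-en-2-ylmagnesium bromide) | C=C(C)[Mg]Br | starting material
8 | (4S)-2,4-dimethyl-5-phenylpent-1-en-3-ol (C3 epimer mixture) | C[C@@H](Cc1ccccc1)C(O)C(C)=C | intermediate
9 | triethyl orthoacetate | CC(OCC)(OCC)OCC | starting material
10 | 1,1-diethoxy-1-{[(4S)-2,4-dimethyl-5-phenylpent-1-en-3-yl]oxy}ethane (mixed orthoester) | C[C@@H](Cc1ccccc1)C(OC(C)(OCC)OCC)C(C)=C | intermediate
11 | 1-ethoxy-1-{[(4S)-2,4-dimethyl-5-phenylpent-1-en-3-yl]oxy}ethene (ketene acetal) | C[C@@H](Cc1ccccc1)C(OC(=C)OCC)C(C)=C | intermediate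
12 | ethyl (4E,6S)-4,6-dimethyl-7-phenylhept-4-enoate | CCOC(=O)CC/C(C)=C/[C@@H](C)Cc1ccccc1 | intermediate
13 | ethylmagnesium bromide | CC[Mg]Br | starting material
14 | 1-[(3E,5S)-3,5-dimethyl-6-phenylhex-3-en-1-yl]cyclopropan-1-ol | OC1(CC/C(C)=C/[C@@H](C)Cc2ccccc2)CC1 | intermediate
15 | di-tert-butyl D-tartrate, di-tert-butyl (2S,3S)-2,3-dihydroxybutanedioate | CC(C)(C)OC(=O)[C@@H](O)[C@H](O)C(=O)OC(C)(C)C | starting material
16 | di-tert-butyl (4S,5S)-2,2-dimethyl-1,3-dioxolane-4,5-dicarboxylate | CC(C)(C)OC(=O)[C@H]1OC(C)(C)O[C@@H]1C(=O)OC(C)(C)C | intermediate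
17 | tert-butyl chlorooxoacetate | CC(C)(C)OC(=O)C(=O)Cl | starting material
18 | lithium ester enolate of 16, lithium tert-butoxy[(5S)-5-(tert-butoxycarbonyl)-2,2-dimethyl-1,3-dioxolan-4-ylidene]methanolate | CC(C)(C)OC(=O)[C@H]1OC(C)(C)OC1=C([O-])OC(C)(C)C.[Li+] | intermediate
19 | di-tert-butyl (4S,5S)-4-[2-(tert-butoxy)-2-oxoacetyl]-2,2-dimethyl-1,3-dioxolane-4,5-dicarboxylate (the two ring esters cis) | CC(C)(C)OC(=O)C(=O)[C@@]1(C(=O)OC(C)(C)C)OC(C)(C)O[C@@H]1C(=O)OC(C)(C)C | intermediate
20 | zinc bis{1-[(3E,5S)-3,5-dimethyl-6-phenylhex-3-en-1-yl]cyclopropan-1-olate} | O([Zn]OC1(CC/C(C)=C/[C@@H](C)Cc2ccccc2)CC1)C1(CC/C(C)=C/[C@@H](C)Cc2ccccc2)CC1 | intermediate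
21 | bis[(6E,8S)-6,8-dimethyl-3-oxo-9-phenylnon-6-en-1-yl]zinc | C/C(=C\[C@@H](C)Cc1ccccc1)CCC(=O)CC[Zn]CCC(=O)CC/C(C)=C/[C@@H](C)Cc1ccccc1 | intermediate
22 | di-tert-butyl (4S,5S)-4-[(2R,8E,10S)-1-(tert-butoxy)-2-hydroxy-8,10-dimethyl-1,5-dioxo-11-phenylundec-8-en-2-yl]-2,2-dimethyl-1,3-dioxolane-4,5-dicarboxylate | C/C(=C\[C@@H](C)Cc1ccccc1)CCC(=O)CC[C@](O)(C(=O)OC(C)(C)C)[C@@]1(C(=O)OC(C)(C)C)OC(C)(C)O[C@@H]1C(=O)OC(C)(C)C | intermediate
23 | (4S,5S)-4-[(1R,7E,9S)-1-carboxy-1-hydroxy-7,9-dimethyl-4-oxo-10-phenyldec-7-en-1-yl]-2,2-dimethyl-1,3-dioxolane-4,5-dicarboxylic acid | C/C(=C\[C@@H](C)Cc1ccccc1)CCC(=O)CC[C@](O)(C(=O)O)[C@@]1(C(=O)O)OC(C)(C)O[C@@H]1C(=O)O | intermediate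
24 | (1S,3S,4S,5R)-1-[(3E,5S)-3,5-dimethyl-6-phenylhex-3-en-1-yl]-4-hydroxy-2,8-dioxabicyclo[3.2.1]octane-3,4,5-tricarboxylic acid | C/C(=C\[C@@H](C)Cc1ccccc1)CC[C@@]12CC[C@@](C(=O)O)(O1)[C@](O)(C(=O)O)[C@@H](C(=O)O)O2 | target

**Step count and risks**

Total step count: 10. Longest linear sequence: 8 (steps 1–6, 9, 10).

The step most likely to fail is step 9. The zinc homoenolate may be protonated to the simple ethyl ketone, may react through its enolised form at C7 instead of C6, or may add to the wrong face at C5. The fallback sets out from 14 and 19 and comes back to the route at 24; it replaces the direct homoenolate by a classical masked one. Ring-opening bromination of 14 with N-bromosuccinimide (CH2Cl2, 0 °C, dark) gives (6E,8S)-1-bromo-6,8-dimethyl-9-phenylnon-6-en-3-one F2. Ketalisation with 2,2-dimethylpropane-1,3-diol (PPTS, benzene, water removal) gives 2-(2-bromoethyl)-2-[(3E,5S)-3,5-dimethyl-6-phenylhex-3-en-1-yl]-5,5-dimethyl-1,3-dioxane F3. Magnesium insertion (Mg, THF, 25 °C) gives {2-[2-((3E,5S)-3,5-dimethyl-6-phenylhex-3-en-1-yl)-5,5-dimethyl-1,3-dioxan-2-yl]ethyl}magnesium bromide F4. Chelation-controlled addition of this Grignard reagent to 19 (THF/CH2Cl2, −78 °C) gives di-tert-butyl (4S,5S)-4-[(2R)-1-(tert-butoxy)-4-{2-[(3E,5S)-3,5-dimethyl-6-phenylhex-3-en-1-yl]-5,5-dimethyl-1,3-dioxan-2-yl}-2-hydroxy-1-oxobutan-2-yl]-2,2-dimethyl-1,3-dioxolane-4,5-dicarboxylate F5. The conditions of step 10 then take this compound to 24, with the dioxane ketal falling off together with the other protecting groups.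

The second is step 8. Enolate 18 fragments by β-elimination of the ring oxygen if it warms above about −70 °C, and O-acylation or attack of 18 on the newly formed keto group can compete. The fallback sets out from 16 and comes back at 19; it makes the C4–C5 bond by aldol addition and adjusts the oxidation level afterwards. Enolate 18 is trapped at −78 °C with tert-butyl glyoxylate to give di-tert-butyl (4R,5S)-4-[2-(tert-butoxy)-1-hydroxy-2-oxoethyl]-2,2-dimethyl-1,3-dioxolane-4,5-dicarboxylate F1 (carbinol epimers; same ring geometry as 19, the descriptor changes only through the priority order). Dess–Martin oxidation of the secondary alcohol then gives 19.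

The third is step 10. The dioxolane sits between ester groups and opens slowly, and the trisubstituted alkene can be protonated in strong acid (addition of trifluoroacetate or cyclisation onto the phenyl ring). The fallback sets out from 22 and comes back at 24; it separates ring formation from ester cleavage. Transketalisation alone with anhydrous HCl (1% w/v) in methanol at 23 °C, driven by the C1 oxocarbenium ion and trapping of acetone by methanol, gives tri-tert-butyl (1S,3S,4S,5R)-1-[(3E,5S)-3,5-dimethyl-6-phenylhex-3-en-1-yl]-4-hydroxy-2,8-dioxabicyclo[3.2.1]octane-3,4,5-tricarboxylate F6. This can be purified on silica, which also removes any C5 epimer. The three tert-butyl esters are then cleaved with 85% aqueous H3PO4 in toluene at 23–40 °C to give 24.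

**Further compounds**

F1 | step 8 | di-tert-butyl (4R,5S)-4-[2-(tert-butoxy)-1-hydroxy-2-oxoethyl]-2,2-dimethyl-1,3-dioxolane-4,5-dicarboxylate (carbinol epimers) | CC(C)(C)OC(=O)C(O)[C@@]1(C(=O)OC(C)(C)C)OC(C)(C)O[C@@H]1C(=O)OC(C)(C)C
F2 | step 9 | (6E,8S)-1-bromo-6,8-dimethyl-9-phenylnon-6-en-3-one | BrCCC(=O)CC/C(C)=C/[C@@H](C)Cc1ccccc1
F3 | step 9 | 2-(2-bromoethyl)-2-[(3E,5S)-3,5-dimethyl-6-phenylhex-3-en-1-yl]-5,5-dimethyl-1,3-dioxane | BrCCC1(CC/C(C)=C/[C@@H](C)Cc2ccccc2)OCC(C)(C)CO1
F4 | step 9 | {2-[2-((3E,5S)-3,5-dimethyl-6-phenylhex-3-en-1-yl)-5,5-dimethyl-1,3-dioxan-2-yl]ethyl}magnesium bromide | Br[Mg]CCC1(CC/C(C)=C/[C@@H](C)Cc2ccccc2)OCC(C)(C)CO1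
F5 | step 9 | di-tert-butyl (4S,5S)-4-[(2R)-1-(tert-butoxy)-4-{2-[(3E,5S)-3,5-dimethyl-6-phenylhex-3-en-1-yl]-5,5-dimethyl-1,3-dioxan-2-yl}-2-hydroxy-1-oxobutan-2-yl]-2,2-dimethyl-1,3-dioxolane-4,5-dicarboxylate | C/C(=C\[C@@H](C)Cc1ccccc1)CCC2(OCC(C)(C)CO2)CC[C@](O)(C(=O)OC(C)(C)C)[C@@]3(C(=O)OC(C)(C)C)OC(C)(C)O[C@@H]3C(=O)OC(C)(C)C
F6 | step 10 | tri-tert-butyl (1S,3S,4S,5R)-1-[(3E,5S)-3,5-dimethyl-6-phenylhex-3-en-1-yl]-4-hydroxy-2,8-dioxabicyclo[3.2.1]octane-3,4,5-tricarboxylate | C/C(=C\[C@@H](C)Cc1ccccc1)CC[C@@]12CC[C@@](C(=O)OC(C)(C)C)(O1)[C@](O)(C(=O)OC(C)(C)C)[C@@H](C(=O)OC(C)(C)C)O2
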